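The tridepside is cut at the ester between rings B and C, and ring C is built as its dihydro form rather than bought as an arene. A Michael–Claisen annulation of benzyl acetoacetate with ethyl crotonate forms C1''–C6'' and C3''–C4'' in one operation. It gives a cyclohexane-2,4-dione that already carries the C1'' benzyl ester and the C6'' methyl. The feature exploited is the oxygen pattern of ring C. Only O4'' is acylated in the target, and in the dione O4'' adjoins the C5'' methylene whereas O2'' is crowded by the C1'' ester. The protected ring A–B acid chloride should therefore esterify O4'' without phenol protection. Dehydrogenation and one hydrogenolysis finish the synthesis.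

Key step: step 1

Remarks
- **Numbering:** ring A is unprimed, ring B primed and ring C double-primed; C1 is always the carbon bearing the carbonyl group.
- **Abbreviations:** "A-acyl" is 4-methoxy-6-methyl-2,2-diphenyl-1,3-benzodioxole-5-carbonyl, that is ring A with O3/O4 tied up as a diphenylmethylene ketal. "AB-acyl" is 2-(benzyloxy)-6-methyl-4-(A-acyloxy)benzoyl.
- **Stereochemistry:** the target is achiral. All chiral ring C intermediates are racemic, and each SMILES shows one enantiomer. The dione is drawn as the diketo tautomer although it is largely enolized.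
- **Assumption:** 5-methylpyrogallol and 2,4-dihydroxy-6-methylbenzaldehyde are bought as catalogue chemicals.

Step 1
Reactants: 1 benzyl acetoacetate; 2 ethyl (E)-crotonate
Product: 4 benzyl trans-6-methyl-2,4-dioxocyclohexane-1-carboxylate (racemic; 1S,6R enantiomer drawn), via Michael adduct 3 (not isolated)
Conditions: NaOCH2Ph (1.1 equiv, 1.0 M in PhCH2OH), toluene, 100 °C, EtOH distilled off; then H2O, Et2O wash, 2 M HCl, 0 °C
Reagents that add atoms: none
Why: NaOCH2Ph deprotonates the active methylene of 1, and this soft enolate adds 1,4 to the β-carbon of 2 (bond C1''–C6'') to give adduct 3. Proton exchange then produces the terminal methyl ketone enolate, which attacks the ethyl ester carbonyl in a favoured 6-(enolendo)-exo-trig Claisen (Dieckmann-type) closure (bond C3''–C4'') and expels ethoxide. This is the classical Michael–Claisen annulation of acetoacetates with crotonates to dihydroresorcylates, and it is pulled forward because the vinylogous acid 4 is removed as its sodium enolate. C6'' arises from achiral partners without facial bias and is racemic, while C1'' stays epimerizable between ketone and ester and should settle under thermodynamic control with CO2Bn and CH3 trans-diequatorial. The step needs C-alkylation at the doubly activated carbon before ring closure and retention of the benzyl ester; the second is secured by matching base and alcohol to that ester and distilling out the liberated ethanol, and the acidic product is freed from benzyl alcohol by base extraction.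

Step 2
Reactants: 5 5-methylpyrogallol (5-methylbenzene-1,2,3-triol)
Product: 6 6-methyl-2,2-diphenyl-1,3-benzodioxol-4-ol
Conditions: Ph2CCl2 (1.05 equiv), Ph2O, 170 °C, N2 stream
Reagents that add atoms: dichlorodiphenylmethane, ClC(Cl)(c1ccccc1)c1ccccc1
Why: Catechol ketalization by double substitution on a gem-dichloride closes the five-membered dioxole, and because 5 is symmetric either vicinal pair of hydroxyls gives the same product with exactly one free phenol.

Step 3
Reactants: 6 6-methyl-2,2-diphenyl-1,3-benzodioxol-4-ol
Product: 7 4-hydroxy-6-methyl-2,2-diphenyl-1,3-benzodioxole-5-carbaldehyde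
Conditions: MgCl2 (2 equiv), Et3N (4 equiv), (CH2O)n (6 equiv), MeCN, reflux; then 1 M HCl
Reagents that add atoms: paraformaldehyde (reacts as formaldehyde), C=O
Why: In the Casnati–Skattebøl ortho-formylation the magnesium phenoxide delivers formaldehyde only to an ortho carbon, the sole free ortho site lies between OH and CH3 (the future C1 of ring A), and a second formaldehyde oxidizes the hydroxymethyl stage by hydride transfer.

Step 4
Reactants: 7 4-hydroxy-6-methyl-2,2-diphenyl-1,3-benzodioxole-5-carbaldehyde
Product: 8 4-methoxy-6-methyl-2,2-diphenyl-1,3-benzodioxole-5-carbaldehyde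
Conditions: MeI (1.5 equiv), K2CO3 (2 equiv), DMF, rt
Reagents that add atoms: iodomethane, CI
Why: Williamson ether synthesis on the only free phenol fixes the O2 methyl ether of ring A, and the polar aprotic solvent overcomes the chelation of that hydroxyl to the formyl group.

Step 5
Reactants: 8 4-methoxy-6-methyl-2,2-diphenyl-1,3-benzodioxole-5-carbaldehyde
Product: 9 4-methoxy-6-methyl-2,2-diphenyl-1,3-benzodioxole-5-carboxylic acid (ring A acid)
Conditions: NaClO2, NaH2PO4, 2-methyl-2-butene, t-BuOH/THF/H2O, rt
Reagents that add atoms: sodium chlorite, [Na+].[O-]Cl=O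
Why: The Pinnick oxidation converts hindered electron-rich benzaldehydes to acids at mildly acidic pH that the diphenylmethylene ketal tolerates, and the alkene traps HOCl before it can chlorinate the ring.

Step 6
Reactants: 9 ring A acid; 10 2,4-dihydroxy-6-methylbenzaldehyde
Product: 11 4-formyl-3-hydroxy-5-methylphenyl 4-methoxy-6-methyl-2,2-diphenyl-1,3-benzodioxole-5-carboxylate
Conditions: DCC (1.2 equiv), DMAP (0.2 equiv), CH2Cl2, 0 °C to rt
Reagents that add atoms: none
Why: Steglich esterification should acylate only O4' of 10, because this phenol is para to the formyl group, more acidic and unencumbered, whereas O2' is locked in a hydrogen bond to the aldehyde oxygen.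

Step 7
Reactants: 11 4-formyl-3-hydroxy-5-methylphenyl A-acyl ester
Product: 12 3-(benzyloxy)-4-formyl-5-methylphenyl 4-methoxy-6-methyl-2,2-diphenyl-1,3-benzodioxole-5-carboxylate
Conditions: BnBr (1.3 equiv), K2CO3 (1.5 equiv), DMF, rt
Reagents that add atoms: benzyl bromide, BrCc1ccccc1
Why: Williamson benzylation caps O2' so that the later acid chloride carries no free phenol, and the depside ester survives the mild carbonate base because its carbonyl is shielded by two ortho substituents.

Step 8
Reactants: 12 3-(benzyloxy)-4-formyl-5-methylphenyl A-acyl ester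
Product: 13 2-(benzyloxy)-6-methyl-4-[(4-methoxy-6-methyl-2,2-diphenyl-1,3-benzodioxole-5-carbonyl)oxy]benzoic acid (ring A–B acid)
Conditions: NaClO2, NaH2PO4, 2-methyl-2-butene, t-BuOH/THF/H2O, rt
Reagents that add atoms: sodium chlorite, [Na+].[O-]Cl=O
Why: A second Pinnick oxidation unmasks the ring B carboxyl from the aldehyde without any ester cleavage step, so the depside bond, benzyl ether and ketal are never exposed to hydrolytic conditions.

Step 9
Reactants: 13 ring A–B acid; 4 benzyl trans-6-methyl-2,4-dioxocyclohexane-1-carboxylate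
Product: 15 benzyl trans-4-(AB-acyloxy)-6-methyl-2-oxocyclohex-3-ene-1-carboxylate (racemic O4'' enol ester), via acid chloride 14 (not isolated)
Conditions: (COCl)2 (1.3 equiv), DMF (cat.), CH2Cl2, 0 °C to rt, evaporate; then 4 (1.05 equiv), Et3N (1.2 equiv), CH2Cl2, 0 °C
Reagents that add atoms: none
Why: This is the standard formation of an enol ester from a cyclohexane-1,3-dione enolate and an aroyl chloride; both oxygens share the enolate charge, so the choice is steric and should fall on O4'' beside the C5'' methylene rather than O2'' beside the ester-bearing C1'', a bias sharpened by the 2,6-disubstituted acyl donor, while omitting DMAP and cyanide removes the catalyst for the O-to-C3'' acyl shift.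

Step 10
Reactants: 15 O4'' enol ester
Product: 19 benzyl 4-(AB-acyloxy)-2-hydroxy-6-methylbenzoate (fully protected tridepside), via selenide 16 (not isolated), via selenoxide 17 (not isolated), via cyclohexadienone 18 (not isolated)
Conditions: PhSeCl (1.1 equiv), pyridine (1.2 equiv), CH2Cl2, 0 °C to rt; 1 M HCl wash; then 30% H2O2 (3 equiv), CH2Cl2, 0 °C to rt; chromatography to remove selenium residues
Reagents that add atoms: none
Why: In this α-selenenylation/selenoxide syn-elimination the β-keto ester carbon C1'' is the most acidic and most enolized site, so selenium should enter there anti to the pseudoaxial C6'' methyl and hence syn to C6''–H; oxidation then triggers elimination to C1''=C6'', and the cross-conjugated dienone 18 tautomerizes irreversibly to the chelated phenol, erasing both stereocentres.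

Step 11
Reactants: 19 fully protected tridepside
Product: 20 4-{[4-(3,4-dihydroxy-2-methoxy-6-methylbenzoyl)oxy-2-hydroxy-6-methylbenzoyl]oxy}-2-hydroxy-6-methylbenzoic acid (CNP0277338.0)
Conditions: H2 (1 atm), Pd/C (10 wt% palladium on carbon), EtOAc/THF, rt
Reagents that add atoms: none
Why: Catalytic hydrogenolysis cleaves every benzylic C–O bond at once (benzyl ester, benzyl ether and the doubly benzylic diphenylmethylene ketal) under neutral, non-nucleophilic conditions, which should leave both depside esters, the aryl methyl ether and the decarboxylation-prone salicylic acid untouched.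

Compound list
1 | benzyl acetoacetate | CC(=O)CC(=O)OCc1ccccc1 | starting material
2 | ethyl (E)-crotonate | C/C=C/C(=O)OCC | starting material
3 | 1-benzyl 5-ethyl 2-acetyl-3-methylpentanedioate (Michael adduct, diastereomer mixture) | CCOC(=O)CC(C)C(C(C)=O)C(=O)OCc1ccccc1 | intermediate
4 | benzyl trans-6-methyl-2,4-dioxocyclohexane-1-carboxylate (racemic) | C[C@@H]1CC(=O)CC(=O)[C@H]1C(=O)OCc1ccccc1 | intermediate
5 | 5-methylpyrogallol | Cc1cc(O)c(O)c(O)c1 | starting material
6 | 6-methyl-2,2-diphenyl-1,3-benzodioxol-4-ol | Cc1cc(O)c2OC(c3ccccc3)(c3ccccc3)Oc2c1 | intermediate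
7 | 4-hydroxy-6-methyl-2,2-diphenyl-1,3-benzodioxole-5-carbaldehyde | Cc1cc2OC(c3ccccc3)(c3ccccc3)Oc2c(O)c1C=O | intermediate
8 | 4-methoxy-6-methyl-2,2-diphenyl-1,3-benzodioxole-5-carbaldehyde | COc1c(C=O)c(C)cc2OC(c3ccccc3)(c3ccccc3)Oc12 | intermediate
9 | 4-methoxy-6-methyl-2,2-diphenyl-1,3-benzodioxole-5-carboxylic acid | COc1c(C(=O)O)c(C)cc2OC(c3ccccc3)(c3ccccc3)Oc12 | intermediate
10 | 2,4-dihydroxy-6-methylbenzaldehyde | Cc1cc(O)cc(O)c1C=O | starting material
11 | 4-formyl-3-hydroxy-5-methylphenyl A-acyl ester | COc1c(C(=O)Oc3cc(C)c(C=O)c(O)c3)c(C)cc2OC(c3ccccc3)(c3ccccc3)Oc12 | intermediate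
12 | 3-(benzyloxy)-4-formyl-5-methylphenyl A-acyl ester | COc1c(C(=O)Oc3cc(C)c(C=O)c(OCc4ccccc4)c3)c(C)cc2OC(c3ccccc3)(c3ccccc3)Oc12 | intermediate
13 | 2-(benzyloxy)-6-methyl-4-(A-acyloxy)benzoic acid | COc1c(C(=O)Oc3cc(C)c(C(=O)O)c(OCc4ccccc4)c3)c(C)cc2OC(c3ccccc3)(c3ccccc3)Oc12 | intermediate
14 | 2-(benzyloxy)-6-methyl-4-(A-acyloxy)benzoyl chloride | COc1c(C(=O)Oc3cc(C)c(C(=O)Cl)c(OCc4ccccc4)c3)c(C)cc2OC(c3ccccc3)(c3ccccc3)Oc12 | intermediate
15 | benzyl trans-4-(AB-acyloxy)-6-methyl-2-oxocyclohex-3-ene-1-carboxylate (racemic) | COc1c(C(=O)Oc3cc(C)c(C(=O)OC4=CC(=O)[C@@H](C(=O)OCc5ccccc5)[C@H](C)C4)c(OCc4ccccc4)c3)c(C)cc2OC(c3ccccc3)(c3ccccc3)Oc12 | intermediate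
16 | benzyl 4-(AB-acyloxy)-6-methyl-2-oxo-1-(phenylselanyl)cyclohex-3-ene-1-carboxylate (racemic; PhSe trans to the C6'' methyl) | COc1c(C(=O)Oc3cc(C)c(C(=O)OC4=CC(=O)[C@@](C(=O)OCc5ccccc5)([Se]c5ccccc5)[C@H](C)C4)c(OCc4ccccc4)c3)c(C)cc2OC(c3ccccc3)(c3ccccc3)Oc12 | intermediate
17 | the corresponding selenoxide (racemic; mixture at selenium) | COc1c(C(=O)Oc3cc(C)c(C(=O)OC4=CC(=O)[C@@](C(=O)OCc5ccccc5)([Se](=O)c5ccccc5)[C@H](C)C4)c(OCc4ccccc4)c3)c(C)cc2OC(c3ccccc3)(c3ccccc3)Oc12 | intermediate
18 | benzyl 4-(AB-acyloxy)-2-methyl-6-oxocyclohexa-1,4-diene-1-carboxylate (keto tautomer of 19) | COc1c(C(=O)Oc3cc(C)c(C(=O)OC4=CC(=O)C(C(=O)OCc5ccccc5)=C(C)C4)c(OCc4ccccc4)c3)c(C)cc2OC(c3ccccc3)(c3ccccc3)Oc12 | intermediate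
19 | benzyl 4-(AB-acyloxy)-2-hydroxy-6-methylbenzoate | COc1c(C(=O)Oc3cc(C)c(C(=O)Oc4cc(C)c(C(=O)OCc5ccccc5)c(O)c4)c(OCc4ccccc4)c3)c(C)cc2OC(c3ccccc3)(c3ccccc3)Oc12 | intermediate
20 | CNP0277338.0 | COc1c(O)c(O)cc(C)c1C(=O)Oc1cc(C)c(C(=O)Oc2cc(C)c(C(=O)O)c(O)c2)c(O)c1 | target

Total step count: 11. Longest linear sequence: 10 (steps 2 to 11; step 1 is the convergent branch).

Steps most likely to fail

1. **Step 9.** The acyl group may be delivered to O2'' as well as O4''. It may also drift on to C3'' by O-to-C migration, or be lost when the vinylogous anhydride hydrolyses on work-up. The fallback reverses the order of esterification and aromatization. Setting out from 4, Br2 in DMF at 0 °C should give the C3''-bromo dione F1. On warming to 80 °C this loses HBr and tautomerizes to benzyl orsellinate F2. Its O4'' phenol (O2'' being chelated to the ester) is then acylated with acid chloride 14 (Et3N, catalytic DMAP, CH2Cl2). This classical depside coupling comes back to the route at 19 and makes step 10 unnecessary.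

2. **Step 10.** The enol acyl group may be stripped by pyridine or peroxide. Selenium may enter on the face of the methyl group, so that no syn hydrogen is available. The peroxide/seleninic acid medium may also over-oxidize the new phenol. The fallback replaces syn-elimination by hydride abstraction from a cyclohexadiene. Setting out from 15, TMSOTf/Et3N in CH2Cl2 at 0 °C should give the 2''-trimethylsilyloxy-1,3-diene F3. DDQ in toluene at rt aromatizes it to the aryl trimethylsilyl ether F4, and dilute aqueous HCl in THF removes silicon. The sequence comes back to the route at 19.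

3. **Step 11.** Hydrogenolysis of the diphenylmethylene ketal may stall after the ordinary benzyl groups have left. Traces of selenium may also slow the catalyst. The fallback separates the two kinds of deprotection. Setting out from 19, TFA in CH2Cl2 with a little water at rt hydrolyses the ketal to the ring A catechol dibenzyl compound F5. Then H2 over Pd/C in EtOAc/THF has only one benzyl ester and one benzyl ether to remove, and the sequence arrives at 20.

Further compounds
F1 | step 9 | benzyl 3-bromo-6-methyl-2,4-dioxocyclohexane-1-carboxylate (racemic, C3'' enolizable) | C[C@@H]1CC(=O)C(Br)C(=O)[C@H]1C(=O)OCc1ccccc1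
F2 | step 9 | benzyl orsellinate (benzyl 2,4-dihydroxy-6-methylbenzoate) | Cc1cc(O)cc(O)c1C(=O)OCc1ccccc1
F3 | step 10 | benzyl 4-(AB-acyloxy)-6-methyl-2-(trimethylsilyloxy)cyclohexa-1,3-diene-1-carboxylate (racemic) | COc1c(C(=O)Oc3cc(C)c(C(=O)OC4=CC(O[Si](C)(C)C)=C(C(=O)OCc5ccccc5)[C@H](C)C4)c(OCc4ccccc4)c3)c(C)cc2OC(c3ccccc3)(c3ccccc3)Oc12
F4 | step 10 | benzyl 4-(AB-acyloxy)-6-methyl-2-(trimethylsilyloxy)benzoate | COc1c(C(=O)Oc3cc(C)c(C(=O)Oc4cc(C)c(C(=O)OCc5ccccc5)c(O[Si](C)(C)C)c4)c(OCc4ccccc4)c3)c(C)cc2OC(c3ccccc3)(c3ccccc3)Oc12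
F5 | step 11 | benzyl 4-{[2-(benzyloxy)-4-(3,4-dihydroxy-2-methoxy-6-methylbenzoyl)oxy-6-methylbenzoyl]oxy}-2-hydroxy-6-methylbenzoate | COc1c(O)c(O)cc(C)c1C(=O)Oc1cc(C)c(C(=O)Oc2cc(C)c(C(=O)OCc3ccccc3)c(O)c2)c(OCc2ccccc2)c1
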